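Everything rests on cutting the cyclobutane bond C6–C11 (target-SMILES numbering: C1 carbinol, C4 and C11 quaternary, C9 ketone). What remains is a cis-fused six–seven bicycle in which C11, carried by the ring-fusion carbon C10 of the seven-membered ring, lies over C6, the carbon 1,3 to C10 in the six-membered ring C5–C10. The key step exploits this contact: a silyl Lewis acid opens the C1–C11 epoxide at tertiary C11 and the γ-carbon C6 of a C9 silyl dienol ether closes the four-membered ring with inversion, delivering the C6–C11 bond, both new stereocentres, the C7–C8 enone and the C1 alcohol in one operation. The precursor is that epoxy silyl dienol ether, assembled by Diels–Alder annulation of an (S)-cycloheptenone.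

Key step: step 17

Remark: ring atoms keep the target numbering throughout (seven-membered ring C1–C2–C3–C4–C5–C10–C11, six-membered ring C5–C6–C7–C8–C9–C10, C12 = the CH2O carbon on C4); α is the side on which H-5 and H-10 lie, β the other side; the bicyclic intermediates are cis-fused bicyclo[5.4.0]undecanes (six–seven, not five–seven); the antipode of the step 1 catalyst is assumed to be the one that gives the S ester.

Step 1
Reactants: 1 tert-butyl 2-oxocycloheptane-1-carboxylate
Product: 2 tert-butyl (S)-1-methyl-2-oxocycloheptane-1-carboxylate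
Conditions: MeI, CsOH·H2O, (S)- or (R)-4,4-dibutyl-2,6-bis(3,4,5-trifluorophenyl)-4,5-dihydro-3H-dinaphtho[2,1-c:1',2'-e]azepinium bromide (2 mol %), toluene, −40 °C
Reagents that add atoms: iodomethane, CI
Why: Phase-transfer-catalysed asymmetric alkylation of a cyclic β-keto ester, in which the chiral ammonium enolate ion pair is methylated on one face and so sets the quaternary C4 as S.

Step 2
Reactants: 2 tert-butyl (S)-1-methyl-2-oxocycloheptane-1-carboxylate
Product: 4 tert-butyl (S)-1-methyl-2-[(trifluoromethanesulfonyl)oxy]cyclohept-2-ene-1-carboxylate, via potassium enolate 3 (not isolated)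
Conditions: KN(SiMe3)2, THF, −78 °C; then PhNTf2, −78 → 0 °C
Reagents that add atoms: N-phenylbis(trifluoromethanesulfonimide), O=S(=O)(N(c1ccccc1)S(=O)(=O)C(F)(F)F)C(F)(F)F
Why: The ketone can enolise only away from the quaternary carbon, so O-triflation of the enolate (enol triflate formation) should give a single regioisomer.

Step 3
Reactants: 4 tert-butyl (S)-1-methyl-2-[(trifluoromethanesulfonyl)oxy]cyclohept-2-ene-1-carboxylate
Product: 5 tert-butyl (S)-1-methylcyclohept-2-ene-1-carboxylate
Conditions: Pd(OAc)2 (5 mol %), PPh3 (10 mol %), HCO2H, n-Bu3N, DMF, 60 °C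
Reagents that add atoms: none
Why: Palladium-catalysed formate reduction of an enol triflate (oxidative addition, formate decarboxylation to the hydride, reductive elimination) replaces OTf by H without touching the ester or the stereocentre.

Step 4
Reactants: 5 tert-butyl (S)-1-methylcyclohept-2-ene-1-carboxylate
Product: 6 [(S)-1-methylcyclohept-2-en-1-yl]methanol
Conditions: LiAlH4, THF, 0 °C → reflux
Reagents that add atoms: none
Why: Hydride reduction of the ester to the neopentyl primary alcohol; the isolated alkene is inert.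

Step 5
Reactants: 6 [(S)-1-methylcyclohept-2-en-1-yl]methanol
Product: 7 (S)-tert-butyldimethyl[(1-methylcyclohept-2-en-1-yl)methoxy]silane
Conditions: t-BuMe2SiCl, imidazole, DMF, rt
Reagents that add atoms: tert-butyldimethylsilyl chloride, CC(C)(C)[Si](C)(C)Cl
Why: Imidazole-mediated silylation of a primary alcohol.

Step 6
Reactants: 7 (S)-tert-butyldimethyl[(1-methylcyclohept-2-en-1-yl)methoxy]silane
Product: 8 (S)-4-{[(tert-butyldimethylsilyl)oxy]methyl}-4-methylcyclohept-2-en-1-one
Conditions: Rh2(cap)4 (dirhodium tetracaprolactamate, 1 mol %), t-BuOOH (70 % aq.), K2CO3 (0.5 equiv), CH2Cl2, rt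
Reagents that add atoms: tert-butyl hydroperoxide, CC(C)(C)OO
Why: Dirhodium-catalysed allylic oxidation; the only allylic C–H bonds are at C11 because the other allylic carbon is the quaternary C4, and the allyl radical should be trapped at the unhindered C11 end.

Step 7
Reactants: 9 but-3-en-2-one
Product: 10 2-[(tert-butyldimethylsilyl)oxy]buta-1,3-diene
Conditions: t-BuMe2SiOTf, Et3N, Et2O, 0 °C
Reagents that add atoms: tert-butyldimethylsilyl trifluoromethanesulfonate, CC(C)(C)[Si](C)(C)OS(=O)(=O)C(F)(F)F
Why: Soft enolisation and O-silylation of methyl vinyl ketone gives the 2-silyloxydiene.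

Step 8
Reactants: 8 (S)-4-{[(tert-butyldimethylsilyl)oxy]methyl}-4-methylcyclohept-2-en-1-one; 10 2-[(tert-butyldimethylsilyl)oxy]buta-1,3-diene
Product: 11 cis-fused Diels–Alder adduct (C11 ketone; C7(OTBS)=C8 silyl enol ether; H-5 and H-10 α; C12 α)
Conditions: AlBr3/AlMe3 (10:1, 0.3 equiv), toluene/CH2Cl2, −20 → 0 °C
Reagents that add atoms: none
Why: Lewis-acid-promoted Diels–Alder reaction in which the nucleophilic CH2 terminus next to the silyloxy carbon bonds to the enone β-carbon C5 (oxygen ends at C7), suprafacial addition makes the ring fusion cis, and the diene should approach anti to the bulkier CH2OTBS group on the neighbouring quaternary C4, so that C6 and C9 end cis to the C4 methyl.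

Step 9
Reactants: 11 cis-fused Diels–Alder adduct
Product: 13 C11 enol triflate (C11(OTf)=C1), via potassium enolate 12 (not isolated)
Conditions: KN(SiMe3)2, THF, −78 °C; then PhNTf2
Reagents that add atoms: N-phenylbis(trifluoromethanesulfonimide), O=S(=O)(N(c1ccccc1)S(=O)(=O)C(F)(F)F)C(F)(F)F
Why: Kinetic deprotonation should take the C1 methylene and not the hindered tertiary ring-fusion C10–H, so the cis fusion is untouched and enol triflate formation places the double bond at C11=C1.

Step 10
Reactants: 13 C11 enol triflate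
Product: 14 C11-methyl diene (C11(CH3)=C1; C7(OTBS)=C8)
Conditions: MeMgBr, Fe(acac)3 (5 mol %), THF/N-methylpyrrolidone, −30 °C
Reagents that add atoms: methylmagnesium bromide, C[Mg]Br
Why: Iron-catalysed Kumada-type cross-coupling of an alkenyl triflate installs the C11 methyl and with it the trisubstituted C11=C1 alkene; silyl ether and silyl enol ether are inert.

Step 11
Reactants: 14 C11-methyl diene
Product: 15 C7 enone (C7=O; C8=C9; C11(CH3)=C1)
Conditions: Pd(OAc)2 (10 mol %), O2 (1 atm), DMSO, 60 °C
Reagents that add atoms: none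
Why: Saegusa oxidation, in which palladation of the regiodefined silyl enol ether at C8 and β-hydride elimination from C9 can give only the C8=C9 enone.

Step 12
Reactants: 15 C7 enone
Product: 16 8α,9α-epoxy C7 ketone
Conditions: 30 % H2O2, NaOH (cat.), MeOH, 0 °C
Reagents that add atoms: hydrogen peroxide, OO
Why: Nucleophilic (Weitz–Scheffer) epoxidation touches only the electron-poor enone alkene, from the side anti to C11; the new centres are erased two steps later.

Step 13
Reactants: 16 8α,9α-epoxy C7 ketone
Product: 18 allylic alcohol (9α-OH; C7=C8; C11(CH3)=C1), via epoxy hydrazone 17 (not isolated)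
Conditions: N2H4·H2O, AcOH (cat.), MeOH, 0 °C → rt
Reagents that add atoms: none
Why: Wharton transposition, in which the epoxy hydrazone fragments with loss of N2 and moves the oxygen from C7 to C9 and the alkene to C7=C8.

Step 14
Reactants: 18 allylic alcohol
Product: 19 C9 enone (C9=O; C7=C8; C11(CH3)=C1)
Conditions: Dess–Martin periodinane, CH2Cl2, 0 °C → rt
Reagents that add atoms: none
Why: Dess–Martin oxidation of a secondary allylic alcohol under non-basic conditions, so that C10, now α to the ketone and allylic, should not enolise.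

Step 15
Reactants: 19 C9 enone
Product: 20 1α,11α-epoxy C9 enone
Conditions: dimethyldioxirane (acetone solution), CH2Cl2, −20 °C
Reagents that add atoms: dimethyldioxirane, CC1(C)OO1
Why: Electrophilic epoxidation takes the electron-rich trisubstituted C11=C1 alkene and not the enone, and should occur on the α side, anti to C9 on the allylic ring-fusion carbon and away from the six-membered ring folded over the β side, which puts the oxygen anti to C6.

Step 16
Reactants: 20 1α,11α-epoxy C9 enone
Product: 21 epoxy silyl dienol ether (1α,11α-epoxide; C6=C7–C8=C9(OSiMe3); key-step precursor)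
Conditions: Me3SiOTf, Et3N, CH2Cl2, −78 → −20 °C; pentane, filtration, used crude
Reagents that add atoms: trimethylsilyl trifluoromethanesulfonate, C[Si](C)(C)OS(=O)(=O)C(F)(F)F
Why: Soft enolisation, in which O-silylation gives a silyloxyallyl cation that Et3N should deprotonate at the exposed γ-methylene C6 and not at the ring-fusion C10–H flanked by the fully substituted C11, giving the linear dienol ether without epimerising C10.

Step 17
Reactants: 21 epoxy silyl dienol ether
Product: 23 (1R,4S,5S,6S,10R,11R)-tricyclic enone alcohol (C7=C8–C9=O; free C1–OH; C12–OTBS), via trimethylsilyl ether 22 (not isolated)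
Conditions: Me3SiOTf (10 mol %), 2,6-di-tert-butyl-4-methylpyridine (10 mol %), CH2Cl2, −78 °C; then K2CO3 (cat.), MeOH, 0 °C
Reagents that add atoms: none
Why: Proposed new method: Me3SiOTf silylates the epoxide oxygen, the C11–O bond lengthens at the tertiary carbon, and C6, the γ-terminus of the silyl dienol ether, attacks C11 from the side opposite oxygen; the silyloxyallyl cation then collapses to the C7–C8 enone and hands Me3Si+ back to triflate, so the C1 oxygen emerges as TMS ether 22, which methanolysis cleaves. The closest known reactions are Lewis-acid openings of epoxides by silyl enol and dienol ethers (vinylogous Mukaiyama-type alkylation), epoxide-initiated cation–olefin cyclisations ended by silyl enol ethers, and the enzymatic closure of the himachalyl to the longipinyl cation. The cyclobutane C5–C6–C11–C10 closes in a 4-exo-tet mode at the epoxide. C11 is set by inversion, which fixes the C1 oxygen anti to C6, and C6 is set because C11, tethered through C10 on the β side, can reach only that face of the diene. The step needs γ- over α-attack (attack by C8 would force sp2 C9 into the four-membered ring) and C–C bond formation faster than a 1,2-hydride shift from C1 to C11. The cis fusion, which can place C11 axial on C10 directly over C6, and charge development in a silyloxyallyl cation and not a cyclobutylcarbinyl cation should secure both.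

Step 18
Reactants: 23 tricyclic enone alcohol
Product: 24 (1R,4S,5S,6S,7R,10R,11R)-7-methyl ketone alcohol
Conditions: Me2CuLi (3 equiv), Et2O, −78 → −30 °C; aq. NH4Cl
Reagents that add atoms: lithium dimethylcuprate, [Li+].C[Cu-]C
Why: Cuprate conjugate addition to the bicyclo[3.1.1]heptenone from the side of the C5–H bridge, anti to the C11 methyl that overhangs the enone, should set C7 with the methyl cis to C5; excess reagent absorbs the free hydroxyl.

Step 19
Reactants: 24 7-methyl ketone alcohol
Product: 25 diol (free C1–OH and C12–OH)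
Conditions: Bu4NF, THF, rt
Reagents that add atoms: none
Why: Fluoride desilylation of the primary TBS ether.

Step 20
Reactants: 25 diol
Product: 26 primary tiglate (C12–O-tigloyl; free C1–OH)
Conditions: tigloyl chloride (1.1 equiv), pyridine, CH2Cl2, −20 → 0 °C
Reagents that add atoms: (E)-2-methylbut-2-enoyl chloride, ClC(=O)/C(C)=C/C
Why: Acylation should take the primary alcohol far faster than the secondary C1–OH next to the quaternary C11, and the E acid chloride keeps its geometry.

Step 21
Reactants: 26 primary tiglate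
Product: 27 CNP0276938.2 (target)
Conditions: angelic acid, 2,4,6-trichlorobenzoyl chloride, Et3N, toluene, rt; then 26, 80 °C
Reagents that add atoms: (Z)-2-methylbut-2-enoic acid, C/C=C(/C)C(=O)O
Why: Yamaguchi esterification through the mixed trichlorobenzoic anhydride, run without DMAP, acylates the hindered C1–OH while keeping the Z (angelate) geometry.

Compound list

1 | tert-butyl 2-oxocycloheptane-1-carboxylate | CC(C)(C)OC(=O)C1CCCCCC1=O | starting material
2 | tert-butyl (S)-1-methyl-2-oxocycloheptane-1-carboxylate | CC(C)(C)OC(=O)[C@@]1(C)CCCCCC1=O | intermediate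
3 | potassium enolate of 2 | CC(C)(C)OC(=O)[C@@]1(C)CCCCC=C1[O-].[K+] | intermediate
4 | tert-butyl (S)-1-methyl-2-[(trifluoromethanesulfonyl)oxy]cyclohept-2-ene-1-carboxylate | CC(C)(C)OC(=O)[C@@]1(C)CCCCC=C1OS(=O)(=O)C(F)(F)F | intermediate
5 | tert-butyl (S)-1-methylcyclohept-2-ene-1-carboxylate | CC(C)(C)OC(=O)[C@@]1(C)CCCCC=C1 | intermediate
6 | [(S)-1-methylcyclohept-2-en-1-yl]methanol | OC[C@@]1(C)CCCCC=C1 | intermediate
7 | (S)-tert-butyldimethyl[(1-methylcyclohept-2-en-1-yl)methoxy]silane | CC(C)(C)[Si](C)(C)OC[C@@]1(C)CCCCC=C1 | intermediate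
8 | (S)-4-{[(tert-butyldimethylsilyl)oxy]methyl}-4-methylcyclohept-2-en-1-one | CC(C)(C)[Si](C)(C)OC[C@@]1(C)CCCC(=O)C=C1 | intermediate
9 | but-3-en-2-one | CC(=O)C=C | starting material
10 | 2-[(tert-butyldimethylsilyl)oxy]buta-1,3-diene | C=CC(=C)O[Si](C)(C)C(C)(C)C | intermediate
11 | cis-fused Diels–Alder adduct: C11 ketone, C7(OTBS)=C8, C4 β-methyl and α-CH2OTBS, H-5 and H-10 α | O=C1CCC[C@](C)(CO[Si](C)(C)C(C)(C)C)[C@H]2CC(O[Si](C)(C)C(C)(C)C)=CC[C@H]21 | intermediate
12 | potassium enolate of 11 (C11–O−, C11=C1) | [K+].[O-]C1=CCC[C@](C)(CO[Si](C)(C)C(C)(C)C)[C@H]2CC(O[Si](C)(C)C(C)(C)C)=CC[C@H]21 | intermediate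
13 | C11 enol triflate, C11(OTf)=C1 | FC(F)(F)S(=O)(=O)OC1=CCC[C@](C)(CO[Si](C)(C)C(C)(C)C)[C@H]2CC(O[Si](C)(C)C(C)(C)C)=CC[C@H]21 | intermediate
14 | C11-methyl diene, C11(CH3)=C1 and C7(OTBS)=C8 | CC1=CCC[C@](C)(CO[Si](C)(C)C(C)(C)C)[C@H]2CC(O[Si](C)(C)C(C)(C)C)=CC[C@H]21 | intermediate
15 | C7 enone, C8=C9, C11(CH3)=C1 | CC1=CCC[C@](C)(CO[Si](C)(C)C(C)(C)C)[C@H]2CC(=O)C=C[C@H]21 | intermediate
16 | 8α,9α-epoxy C7 ketone | CC1=CCC[C@](C)(CO[Si](C)(C)C(C)(C)C)[C@H]2CC(=O)[C@@H]3O[C@@H]3[C@H]21 | intermediate
17 | hydrazone of 16 | CC1=CCC[C@](C)(CO[Si](C)(C)C(C)(C)C)[C@H]2CC(=NN)[C@@H]3O[C@@H]3[C@H]21 | intermediate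
18 | allylic alcohol, 9α-OH, C7=C8, C11(CH3)=C1 | CC1=CCC[C@](C)(CO[Si](C)(C)C(C)(C)C)[C@H]2CC=C[C@H](O)[C@H]21 | intermediate
19 | C9 enone, C7=C8, C11(CH3)=C1 | CC1=CCC[C@](C)(CO[Si](C)(C)C(C)(C)C)[C@H]2CC=CC(=O)[C@H]21 | intermediate
20 | 1α,11α-epoxy C9 enone | O1[C@@H]2CC[C@](C)(CO[Si](C)(C)C(C)(C)C)[C@H]3CC=CC(=O)[C@H]3[C@]12C | intermediate
21 | epoxy silyl dienol ether, 1α,11α-epoxide, C6=C7–C8=C9(OSiMe3) | O1[C@@H]2CC[C@](C)(CO[Si](C)(C)C(C)(C)C)[C@H]3C=CC=C(O[Si](C)(C)C)[C@H]3[C@]12C | intermediate
22 | C1 trimethylsilyl ether of 23 | C[Si](C)(C)O[C@@H]1CC[C@](C)(CO[Si](C)(C)C(C)(C)C)[C@H]2[C@@H]3C=CC(=O)[C@H]2[C@@]31C | intermediate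
23 | (1R,4S,5S,6S,10R,11R)-tricyclic C7–C8 enone, C9 ketone, free C1–OH, C12–OTBS | O[C@@H]1CC[C@](C)(CO[Si](C)(C)C(C)(C)C)[C@H]2[C@@H]3C=CC(=O)[C@H]2[C@@]31C | intermediate
24 | (1R,4S,5S,6S,7R,10R,11R)-7-methyl C9 ketone, free C1–OH, C12–OTBS | O[C@@H]1CC[C@](C)(CO[Si](C)(C)C(C)(C)C)[C@H]2[C@@H]3[C@H](C)CC(=O)[C@H]2[C@@]31C | intermediate
25 | diol, free C1–OH and C12–OH | O[C@@H]1CC[C@](C)(CO)[C@H]2[C@@H]3[C@H](C)CC(=O)[C@H]2[C@@]31C | intermediate
26 | C12 tiglate, free C1–OH | O[C@@H]1CC[C@](C)(COC(=O)/C(C)=C/C)[C@H]2[C@@H]3[C@H](C)CC(=O)[C@H]2[C@@]31C | intermediate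
27 | CNP0276938.2, C1 angelate and C12 tiglate | C/C=C(/C)C(=O)O[C@@H]1CC[C@](C)(COC(=O)/C(C)=C/C)[C@H]2[C@@H]3[C@H](C)CC(=O)[C@H]2[C@@]31C | target

Total steps: 21. Longest linear sequence: 20 (steps 1–6 and 8–21; step 7 is a one-step side branch).

Steps most likely to fail

Step 17. After ionisation at C11, a 1,2-hydride shift from C1 (giving a C1 ketone), proton loss to an allylic silyl ether, or protodesilylation of the dienol ether may outrun four-membered ring closure. The fallback uses known chemistry, sets out from 15 and comes back at 23. Dimethyldioxirane would epoxidise C11=C1 of 15 to the 1α,11α-epoxy C7 enone F1. LiN(iPr)2 at −78 °C would give the kinetic cross-conjugated lithium enolate F2 by deprotonation at C6. On warming, its C6 should open the epoxide at C11 with inversion, in the anionic 4-exo-tet mode known from epoxy-nitrile cyclisations, which also attack the more substituted epoxide carbon; this gives the tricyclic C7 ketone F3 (C8=C9 enone, free C1–OH). The carbonyl is then moved as in the main route: alkaline H2O2 to the epoxy ketone F4, hydrazine through the hydrazone F5 to the allylic diol F6 (Wharton transposition), and MnO2, which oxidises only the allylic C9–OH, to 23.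

Step 8. The γ,γ-disubstituted enone may react slowly, the Lewis acid may stop at Mukaiyama–Michael addition or epimerise C10 next to the C11 ketone, and discrimination between the two faces set by C4 may erode. The fallback sets out from 8 and comes back at 15. Heating 8 without Lewis acid with the far more reactive (E)-1-(dimethylamino)-3-(tert-butyldimethylsilyloxy)buta-1,3-diene would give the amino silyl enol ether adduct F7. The sequence of steps 9 and 10 (potassium enolate F8, enol triflate F9, C11-methyl amino diene F10) followed by dilute HCl, which hydrolyses the enol ether and eliminates dimethylamine, would deliver enone 15 directly and save the Saegusa step.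

Step 16. Deprotonation may occur at C10 instead of C6, which would give the cross-conjugated ether and invite β-elimination of the epoxide, or the silyl triflate may open the epoxide. The fallback sets out from 20 and comes back at 21. PPh3-catalysed 1,4-addition of PhSeSiMe3 to 20 would give the 7-phenylselanyl silyl enol ether F11, whose enol ether position is fixed by the conjugate addition. Oxidation at selenium with one equivalent of peracid at −78 °C to the selenoxide F12 and syn-elimination on warming with Et3N, possible only toward C6, would give 21.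

Further compounds

F1 | step 17 | 1α,11α-epoxy C7 enone | O1[C@@H]2CC[C@](C)(CO[Si](C)(C)C(C)(C)C)[C@H]3CC(=O)C=C[C@H]3[C@]12C
F2 | step 17 | lithium enolate of F1 (C7–O−, C6=C7, C8=C9) | [Li+].O1[C@@H]2CC[C@](C)(CO[Si](C)(C)C(C)(C)C)[C@H]3C=C([O-])C=C[C@H]3[C@]12C
F3 | step 17 | tricyclic C7 ketone, C8=C9, free C1–OH | O[C@@H]1CC[C@](C)(CO[Si](C)(C)C(C)(C)C)[C@H]2[C@@H]3C(=O)C=C[C@H]2[C@@]31C
F4 | step 17 | tricyclic 8,9-epoxy C7 ketone (epoxide on the C5 side) | O[C@@H]1CC[C@](C)(CO[Si](C)(C)C(C)(C)C)[C@H]2[C@@H]3C(=O)[C@@H]4O[C@@H]4[C@H]2[C@@]31C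
F5 | step 17 | hydrazone of F4 | O[C@@H]1CC[C@](C)(CO[Si](C)(C)C(C)(C)C)[C@H]2[C@@H]3C(=NN)[C@@H]4O[C@@H]4[C@H]2[C@@]31C
F6 | step 17 | tricyclic allylic diol, C1–OH and C9–OH, C7=C8 | O[C@@H]1CC[C@](C)(CO[Si](C)(C)C(C)(C)C)[C@H]2[C@@H]3C=C[C@H](O)[C@H]2[C@@]31C
F7 | step 8 | amino silyl enol ether adduct, 9β-NMe2, C7(OTBS)=C8, C11 ketone | O=C1CCC[C@](C)(CO[Si](C)(C)C(C)(C)C)[C@H]2CC(O[Si](C)(C)C(C)(C)C)=C[C@@H](N(C)C)[C@H]21
F8 | step 8 | potassium enolate of F7 (C11–O−, C11=C1) | [K+].[O-]C1=CCC[C@](C)(CO[Si](C)(C)C(C)(C)C)[C@H]2CC(O[Si](C)(C)C(C)(C)C)=C[C@@H](N(C)C)[C@H]21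
F9 | step 8 | C11 enol triflate of F7 | FC(F)(F)S(=O)(=O)OC1=CCC[C@](C)(CO[Si](C)(C)C(C)(C)C)[C@H]2CC(O[Si](C)(C)C(C)(C)C)=C[C@@H](N(C)C)[C@H]21
F10 | step 8 | C11-methyl amino diene, C11(CH3)=C1, C7(OTBS)=C8, 9β-NMe2 | CC1=CCC[C@](C)(CO[Si](C)(C)C(C)(C)C)[C@H]2CC(O[Si](C)(C)C(C)(C)C)=C[C@@H](N(C)C)[C@H]21
F11 | step 16 | 7α-phenylselanyl silyl enol ether, C8=C9(OSiMe3), 1α,11α-epoxide | O1[C@@H]2CC[C@](C)(CO[Si](C)(C)C(C)(C)C)[C@H]3C[C@H]([Se]c4ccccc4)C=C(O[Si](C)(C)C)[C@H]3[C@]12C
F12 | step 16 | selenoxide of F11 | O1[C@@H]2CC[C@](C)(CO[Si](C)(C)C(C)(C)C)[C@H]3C[C@H]([Se](=O)c4ccccc4)C=C(O[Si](C)(C)C)[C@H]3[C@]12C
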